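**Retrosynthetic overview**
1. The target comes from a 2-alkylresorcinol by ortho-formylation after O-demethylation; the axial secondary alcohol comes from bulky-hydride reduction of the corresponding ketone.
2. Ring A (formed second) comes from a radical epoxide–alkene cyclisation of an (S)-epoxide onto the cyclohexene of ring B; the epoxide comes from a Shi epoxidation.
3. The homoprenyl chain is attached by Negishi coupling to a ring B enol triflate, made by conjugate reduction and triflation of an enone.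
4. The quaternary carbon comes from α′-benzylation of (5R)-5,6-dimethylcyclohex-2-enone, anti to the neighbouring methyl, with a 2,6-dimethoxybenzyl bromide.
5. Ring B (formed first) comes from an amine-catalysed asymmetric Michael–aldol annulation of crotonaldehyde with tert-butyl 2-methylacetoacetate, which sets the first stereocentre.

Assumption: the target is the open hydroxy-aldehyde as drawn; decalin positions are called C1–C11 in the drimane sense (C3 carbinol, C4 CMe2, C5 ring-fusion CH, C8 CHMe, C9 quaternary, C10 ring-fusion sp2 carbon, C11 benzylic CH2); metal alkoxides that are only protonated on work-up are not numbered.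

**Step 1**
Reactants: 1 (E)-but-2-enal (crotonaldehyde); 2 tert-butyl 2-methyl-3-oxobutanoate
Product: 5 (5R)-5,6-dimethylcyclohex-2-en-1-one (C6 epimer mixture), via Michael adduct 3 (not isolated), via cyclised tert-butyl ester 4 (not isolated)
Conditions: (S)-2-{bis[3,5-bis(trifluoromethyl)phenyl](trimethylsilyloxy)methyl}pyrrolidine (10 mol%), PhCO2H (10 mol%), neat, rt; then p-TsOH·H2O (20 mol%), toluene, 80 °C
Reagents that add atoms: none
Why: Proposed new method: iminium-activated Michael addition of an α-methylated β-keto ester to crotonaldehyde, in which the diarylprolinol silyl ether shields one face of the E-iminium ion so the donor bonds anti to the bulky group and gives the 3R adduct whatever its own α-substituent, followed by acid-mediated aldol condensation, loss of isobutene and decarboxylation that erases the transient quaternary carbon and leaves C8 as R; the closest known reaction is the amine-catalysed Michael–aldol annulation of α-unsubstituted β-keto esters with enals to 5-substituted cyclohex-2-enones, not shown for α-alkyl donors that must form a quaternary carbon in the C–C bond-forming event.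

**Step 2**
Reactants: 6 methyl 3,5-dimethoxy-4-methylbenzoate
Product: 7 methyl 4-(bromomethyl)-3,5-dimethoxybenzoate
Conditions: N-bromosuccinimide, AIBN (cat.), PhCF3, 80 °C
Reagents that add atoms: N-bromosuccinimide, O=C1CCC(=O)N1Br
Why: Wohl–Ziegler radical bromination is selective for the single benzylic methyl group because the ester deactivates the ring toward electrophilic bromination, and no stereocentre is involved.

**Step 3**
Reactants: 5 (5R)-5,6-dimethylcyclohex-2-en-1-one; 7 methyl 4-(bromomethyl)-3,5-dimethoxybenzoate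
Product: 9 methyl 4-{[(1S,6R)-1,6-dimethyl-2-oxocyclohex-3-en-1-yl]methyl}-3,5-dimethoxybenzoate, via lithium enolate 8 (not isolated)
Conditions: LiN(i-Pr)2 (1.1 equiv), THF, −78 °C; then 7, DMPU, −78 → −20 °C
Reagents that add atoms: none
Why: kinetic α′-deprotonation gives the cross-conjugated enolate 8 (both C6 epimers of 5 converge), and SN2 enolate alkylation by the benzylic bromide occurs anti to the adjacent C8 methyl group (pseudoaxial to avoid A(1,2) strain with the enolate methyl), which creates the C9 quaternary centre with the two methyl groups cis.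

**Step 4**
Reactants: 9 methyl 4-{[(1S,6R)-1,6-dimethyl-2-oxocyclohex-3-en-1-yl]methyl}-3,5-dimethoxybenzoate
Product: 11 methyl 4-{[(1S,6R)-1,6-dimethyl-2-(trifluoromethylsulfonyloxy)cyclohex-2-en-1-yl]methyl}-3,5-dimethoxybenzoate, via lithium enolate 10 (not isolated)
Conditions: LiBH(s-Bu)3 (1.1 equiv), THF, −78 °C; then PhNTf2, −78 °C → rt
Reagents that add atoms: N-phenylbis(trifluoromethanesulfonimide), O=S(=O)(N(c1ccccc1)S(=O)(=O)C(F)(F)F)C(F)(F)F
Why: conjugate (1,4) hydride reduction of the β-unsubstituted enone gives the enolate on the only enolisable side (C9 is quaternary) and O-triflation traps it as the C10–C5 enol triflate, a reduction–triflation sequence that touches no stereocentre.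

**Step 5**
Reactants: 11 methyl 4-{[(1S,6R)-1,6-dimethyl-2-(trifluoromethylsulfonyloxy)cyclohex-2-en-1-yl]methyl}-3,5-dimethoxybenzoate; 12 5-bromo-2-methylpent-2-ene
Product: 14 methyl 4-{[(1S,6R)-1,6-dimethyl-2-(4-methylpent-3-en-1-yl)cyclohex-2-en-1-yl]methyl}-3,5-dimethoxybenzoate, via organozinc bromide 13 (not isolated)
Conditions: 12, Zn dust, LiCl, THF, 50 °C; then 11, Pd(dppf)Cl2 (5 mol%), 60 °C
Reagents that add atoms: none
Why: Negishi cross-coupling of an alkenyl triflate with a primary alkylzinc halide tolerates the ester and forms the C10–C1 bond without moving the alkene; no stereocentre is formed.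

**Step 6**
Reactants: 14 methyl 4-{[(1S,6R)-1,6-dimethyl-2-(4-methylpent-3-en-1-yl)cyclohex-2-en-1-yl]methyl}-3,5-dimethoxybenzoate
Product: 15 methyl 4-({(1S,6R)-2-[2-((2S)-3,3-dimethyloxiran-2-yl)ethyl]-1,6-dimethylcyclohex-2-en-1-yl}methyl)-3,5-dimethoxybenzoate
Conditions: ent-Shi ketone (1,2:4,5-di-O-isopropylidene-β-L-erythro-2,3-hexodiulo-2,6-pyranose, 30 mol%), KHSO5 (as 2KHSO5·KHSO4·K2SO4), K2CO3, Bu4NHSO4, MeCN/CH2(OMe)2/aq. Na2B4O7 buffer, 0 °C
Reagents that add atoms: potassium peroxymonosulfate (KHSO5), [K+].[O-]S(=O)(=O)OO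
Why: Shi asymmetric epoxidation by the chiral dioxirane (spiro transition state) is selective for the unhindered terminal trisubstituted alkene over the ring alkene flanked by the quaternary carbon, and the L-series ketone delivers oxygen to the face that gives the (S)-epoxide at C3.

**Step 7**
Reactants: 15 methyl 4-({(1S,6R)-2-[2-((2S)-3,3-dimethyloxiran-2-yl)ethyl]-1,6-dimethylcyclohex-2-en-1-yl}methyl)-3,5-dimethoxybenzoate
Product: 16 methyl 4-{[(1S,2R,4aR,6S)-6-hydroxy-1,2,5,5-tetramethyl-1,2,3,4,4a,5,6,7-octahydronaphthalen-1-yl]methyl}-3,5-dimethoxybenzoate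
Conditions: Cp2TiCl2 (2.5 equiv), Mn dust, THF, rt; then 1 M HCl
Reagents that add atoms: none
Why: Cp2TiCl (trivalent titanium) opens the epoxide homolytically to the tertiary C4 radical, which closes 6-endo onto C5 through a chair transition state with the C3–O–Ti group equatorial (so the (S)-epoxide fixes C5 as R, H-5 trans to the C3 oxygen), and the tertiary C10 radical is trapped by a second Cp2TiCl and loses the unhindered H-1 by β-hydride elimination to give the C1–C10 alkene (radical epoxypolyene cyclisation of the Nugent–RajanBabu type).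

**Step 8**
Reactants: 16 methyl 4-{[(1S,2R,4aR,6S)-6-hydroxy-1,2,5,5-tetramethyl-1,2,3,4,4a,5,6,7-octahydronaphthalen-1-yl]methyl}-3,5-dimethoxybenzoate
Product: 17 methyl 4-{[(1S,2R,4aR)-1,2,5,5-tetramethyl-6-oxo-1,2,3,4,4a,5,6,7-octahydronaphthalen-1-yl]methyl}-3,5-dimethoxybenzoate
Conditions: Dess–Martin periodinane, NaHCO3, CH2Cl2, 0 °C → rt
Reagents that add atoms: none
Why: Dess–Martin oxidation under buffered, non-enolising conditions converts the hindered equatorial alcohol into the ketone without moving the β,γ-alkene into conjugation and without touching C5, C8 or C9.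

**Step 9**
Reactants: 17 methyl 4-{[(1S,2R,4aR)-1,2,5,5-tetramethyl-6-oxo-1,2,3,4,4a,5,6,7-octahydronaphthalen-1-yl]methyl}-3,5-dimethoxybenzoate
Product: 19 (2R,5S,6R,8aR)-5-{[4-(hydroxymethyl)-2,6-dimethoxyphenyl]methyl}-1,1,5,6-tetramethyl-1,2,3,5,6,7,8,8a-octahydronaphthalen-2-ol, via 3α-hydroxy ester 18 (not isolated)
Conditions: LiBH(s-Bu)3 (1.3 equiv), THF, −78 °C; then LiAlH4, −78 → 0 °C; aq. KNaC4H4O6
Reagents that add atoms: none
Why: the bulky hydride attacks the C3 ketone along the equatorial trajectory, on the face opposite to axial H-5, and so gives the axial 3α (R) alcohol (substrate-controlled stereoselective ketone reduction), after which LiAlH4 reduces the aryl ester to the benzylic alcohol in the same flask.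

**Step 10**
Reactants: 19 (2R,5S,6R,8aR)-5-{[4-(hydroxymethyl)-2,6-dimethoxyphenyl]methyl}-1,1,5,6-tetramethyl-1,2,3,5,6,7,8,8a-octahydronaphthalen-2-ol
Product: 20 2-{[(1S,2R,4aR,6R)-6-hydroxy-1,2,5,5-tetramethyl-1,2,3,4,4a,5,6,7-octahydronaphthalen-1-yl]methyl}-5-(hydroxymethyl)benzene-1,3-diol
Conditions: NaSEt (10 equiv), DMF, 140 °C; then 1 M HCl
Reagents that add atoms: none
Why: SN2 O-demethylation by ethanethiolate in a dipolar aprotic solvent cleaves both aryl methyl ethers under basic conditions that leave the alkene, the two alcohols and all stereocentres untouched.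

**Step 11**
Reactants: 20 2-{[(1S,2R,4aR,6R)-6-hydroxy-1,2,5,5-tetramethyl-1,2,3,4,4a,5,6,7-octahydronaphthalen-1-yl]methyl}-5-(hydroxymethyl)benzene-1,3-diol
Product: 21 2,4-dihydroxy-3-{[(1S,2R,4aR,6R)-6-hydroxy-1,2,5,5-tetramethyl-1,2,3,4,4a,5,6,7-octahydronaphthalen-1-yl]methyl}-6-(hydroxymethyl)benzaldehyde
Conditions: MgCl2, Et3N, (CH2O)n, MeCN, reflux; then 1 M HCl
Reagents that add atoms: paraformaldehyde (formaldehyde), C=O
Why: magnesium-mediated ortho-formylation (Casnati–Skattebøl reaction) delivers formaldehyde ortho to a phenoxide within a chelate and oxidises the resulting benzylic alkoxide to the aldehyde, and the two free ring positions are equivalent so only one mono-aldehyde can form.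

**Compound list**
1 | (E)-but-2-enal | C/C=C/C=O | starting material
2 | tert-butyl 2-methyl-3-oxobutanoate | CC(=O)C(C)C(=O)OC(C)(C)C | starting material
3 | tert-butyl (3R)-2-acetyl-2,3-dimethyl-5-oxopentanoate (C2 epimers) | C[C@H](CC=O)C(C)(C(C)=O)C(=O)OC(C)(C)C | intermediate
4 | tert-butyl (6R)-1,6-dimethyl-2-oxocyclohex-3-ene-1-carboxylate (C1 epimers) | C[C@@H]1CC=CC(=O)C1(C)C(=O)OC(C)(C)C | intermediate
5 | (5R)-5,6-dimethylcyclohex-2-en-1-one (C6 epimers) | C[C@@H]1CC=CC(=O)C1C | intermediate
6 | methyl 3,5-dimethoxy-4-methylbenzoate | COC(=O)c1cc(OC)c(C)c(OC)c1 | starting material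
7 | methyl 4-(bromomethyl)-3,5-dimethoxybenzoate | COC(=O)c1cc(OC)c(CBr)c(OC)c1 | intermediate
8 | lithium (3R)-2,3-dimethylcyclohexa-1,5-dien-1-olate | C[C@@H]1CC=CC([O-])=C1C.[Li+] | intermediate
9 | methyl 4-{[(1S,6R)-1,6-dimethyl-2-oxocyclohex-3-en-1-yl]methyl}-3,5-dimethoxybenzoate | C[C@@H]1CC=CC(=O)[C@@]1(C)Cc1c(OC)cc(cc1OC)C(=O)OC | intermediate
10 | lithium (5R,6S)-6-{[2,6-dimethoxy-4-(methoxycarbonyl)phenyl]methyl}-5,6-dimethylcyclohex-1-en-1-olate | C[C@@H]1CCC=C([O-])[C@@]1(C)Cc1c(OC)cc(cc1OC)C(=O)OC.[Li+] | intermediate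
11 | methyl 4-{[(1S,6R)-1,6-dimethyl-2-(trifluoromethylsulfonyloxy)cyclohex-2-en-1-yl]methyl}-3,5-dimethoxybenzoate | C[C@@H]1CCC=C(OS(=O)(=O)C(F)(F)F)[C@@]1(C)Cc1c(OC)cc(cc1OC)C(=O)OC | intermediate
12 | 5-bromo-2-methylpent-2-ene | CC(C)=CCCBr | starting material
13 | (4-methylpent-3-en-1-yl)zinc bromide | CC(C)=CCC[Zn]Br | intermediate
14 | methyl 4-{[(1S,6R)-1,6-dimethyl-2-(4-methylpent-3-en-1-yl)cyclohex-2-en-1-yl]methyl}-3,5-dimethoxybenzoate | C[C@@H]1CCC=C(CCC=C(C)C)[C@@]1(C)Cc1c(OC)cc(cc1OC)C(=O)OC | intermediate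
15 | methyl 4-({(1S,6R)-2-[2-((2S)-3,3-dimethyloxiran-2-yl)ethyl]-1,6-dimethylcyclohex-2-en-1-yl}methyl)-3,5-dimethoxybenzoate | C[C@@H]1CCC=C(CC[C@@H]2OC2(C)C)[C@@]1(C)Cc1c(OC)cc(cc1OC)C(=O)OC | intermediate
16 | methyl 4-{[(1S,2R,4aR,6S)-6-hydroxy-1,2,5,5-tetramethyl-1,2,3,4,4a,5,6,7-octahydronaphthalen-1-yl]methyl}-3,5-dimethoxybenzoate | C[C@@H]1CC[C@@H]2C(=CC[C@H](O)C2(C)C)[C@@]1(C)Cc1c(OC)cc(cc1OC)C(=O)OC | intermediate
17 | methyl 4-{[(1S,2R,4aR)-1,2,5,5-tetramethyl-6-oxo-1,2,3,4,4a,5,6,7-octahydronaphthalen-1-yl]methyl}-3,5-dimethoxybenzoate | C[C@@H]1CC[C@@H]2C(=CCC(=O)C2(C)C)[C@@]1(C)Cc1c(OC)cc(cc1OC)C(=O)OC | intermediate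
18 | methyl 4-{[(1S,2R,4aR,6R)-6-hydroxy-1,2,5,5-tetramethyl-1,2,3,4,4a,5,6,7-octahydronaphthalen-1-yl]methyl}-3,5-dimethoxybenzoate (present as its lithium alkoxide) | C[C@@H]1CC[C@@H]2C(=CC[C@@H](O)C2(C)C)[C@@]1(C)Cc1c(OC)cc(cc1OC)C(=O)OC | intermediate
19 | (2R,5S,6R,8aR)-5-{[4-(hydroxymethyl)-2,6-dimethoxyphenyl]methyl}-1,1,5,6-tetramethyl-1,2,3,5,6,7,8,8a-octahydronaphthalen-2-ol | C[C@@H]1CC[C@@H]2C(=CC[C@@H](O)C2(C)C)[C@@]1(C)Cc1c(OC)cc(CO)cc1OC | intermediate
20 | 2-{[(1S,2R,4aR,6R)-6-hydroxy-1,2,5,5-tetramethyl-1,2,3,4,4a,5,6,7-octahydronaphthalen-1-yl]methyl}-5-(hydroxymethyl)benzene-1,3-diol | C[C@@H]1CC[C@@H]2C(=CC[C@@H](O)C2(C)C)[C@@]1(C)Cc1c(O)cc(CO)cc1O | intermediate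
21 | 2,4-dihydroxy-3-{[(1S,2R,4aR,6R)-6-hydroxy-1,2,5,5-tetramethyl-1,2,3,4,4a,5,6,7-octahydronaphthalen-1-yl]methyl}-6-(hydroxymethyl)benzaldehyde | C[C@@H]1CC[C@@H]2C(=CC[C@@H](O)C2(C)C)[C@@]1(C)Cc1c(O)cc(CO)c(C=O)c1O | target

**Step count**
Total: 11 steps. Longest linear sequence: 10 steps (1, 3–11; the aryl branch 2, 3–11 is equally long).

**Steps most likely to fail**

Step 1 (proposed new annulation). The α-methyl donor is less acidic and more hindered than the parent β-keto ester, so the Michael addition may be slow or poorly enantioselective. The fallback uses the known annulation and sets out from 1. tert-Butyl 3-oxobutanoate is added under the same amine catalyst to give tert-butyl (3R)-2-acetyl-3-methyl-5-oxopentanoate F1. With p-TsOH in toluene at 80 °C this closes to tert-butyl (6R)-6-methyl-2-oxocyclohex-3-ene-1-carboxylate F2, which loses isobutene and CO2 to give (5R)-5-methylcyclohex-2-en-1-one F3. Kinetic deprotonation with LiN(i-Pr)2 (THF, −78 °C) gives lithium (3R)-3-methylcyclohexa-1,5-dien-1-olate F4, and methylation with iodomethane comes back to the route at 5, at the cost of one extra step.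

Step 7 (radical cyclisation). Closure onto the hindered ring alkene may be slower than premature quenching of the C4 radical, and the alkene may form in the wrong position. The fallback sets out from 15 and comes back at 16. It leaves the radical manifold for a cationic epoxide–alkene cyclisation with MeAlCl2 in CH2Cl2 at −78 °C. The epoxide again imposes the chair closure, and the C10 cation loses H-1. No new compound is made.

Step 3 (quaternary carbon by benzylation). The fully substituted enolate may exchange protons to the extended dienolate, or react slowly with the doubly ortho-substituted bromide. The fallback sets out from 7 and comes back at 9. Kornblum oxidation of 7 (NaHCO3, DMSO, 90 °C) gives methyl 4-formyl-3,5-dimethoxybenzoate F5. Enolate 8 adds to it at −78 °C (aldol addition, same face anti to the C8 methyl) to give methyl 4-{hydroxy[(1R,6R)-1,6-dimethyl-2-oxocyclohex-3-en-1-yl]methyl}-3,5-dimethoxybenzoate F6. This adduct cannot dehydrate, and ionic deoxygenation of its benzylic carbinol with Et3SiH/CF3CO2H (CH2Cl2, 0 °C) gives 9.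

**Further compounds**
F1 | step 1 | tert-butyl (3R)-2-acetyl-3-methyl-5-oxopentanoate | C[C@H](CC=O)C(C(C)=O)C(=O)OC(C)(C)C
F2 | step 1 | tert-butyl (6R)-6-methyl-2-oxocyclohex-3-ene-1-carboxylate | C[C@@H]1CC=CC(=O)C1C(=O)OC(C)(C)C
F3 | step 1 | (5R)-5-methylcyclohex-2-en-1-one | C[C@@H]1CC=CC(=O)C1
F4 | step 1 | lithium (3R)-3-methylcyclohexa-1,5-dien-1-olate | C[C@@H]1CC=CC([O-])=C1.[Li+]
F0 | step 7 | none | none
F5 | step 3 | methyl 4-formyl-3,5-dimethoxybenzoate | COC(=O)c1cc(OC)c(C=O)c(OC)c1
F6 | step 3 | methyl 4-{hydroxy[(1R,6R)-1,6-dimethyl-2-oxocyclohex-3-en-1-yl]methyl}-3,5-dimethoxybenzoate | C[C@@H]1CC=CC(=O)[C@@]1(C)C(O)c1c(OC)cc(cc1OC)C(=O)OC
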